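Ring B (drimane numbering) holds the C6=C7 alkene conjugated to the exocyclic C8=C12 methylene, a 2-methylenecyclohex-3-ene that maps onto a vinylallene Diels–Alder adduct. The route therefore cuts C5–C10 and C8–C9. One intramolecular [4+2] of an acyclic vinylallene (C5=C6–C7=C8=C12) onto an (E)-β-methyl enoyl imide (C9=C10), joined through the C1–C4 chain, closes rings A and B together. It sets C5, C9 and C10 under control of an (S)-4-benzyloxazolidinone. The precursor is a linear keto imide with a gem-dimethyl group at C4 and a C3 ketone. Ketone reduction, reductive auxiliary removal and Mitsunobu attachment of umbelliferone finish the target.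

Key step: step 10

Remark (notation and reading of the target): drimane numbering is used throughout (ring A = C1–C5 and C10; ring B = C5–C10; C11 = CH2 on C9; C12 = CH2 on C8; C15 = methyl on C10). The SMILES is read as 3α-OH (axial), 5α-H, 9α-H and 10β-CH3, that is (3R,5R,9S,10S).

Step 1
Reactants: 1 4-pentyn-1-ol
Product: 3 methyl (2E)-6-hydroxy-3-methylhex-2-enoate, via alkenylalane 2 (not isolated)
Conditions: AlMe3 (3 equiv), Cp2ZrCl2 (0.25 equiv), CH2Cl2, 0 °C to rt; then ClCO2Me, 0 °C to rt; cold dilute HCl work-up
Reagents that add atoms: trimethylaluminium C[Al](C)C; methyl chloroformate COC(=O)Cl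
Why: Negishi carboalumination: after one equivalent of AlMe3 has capped the hydroxyl as its aluminium alkoxide, zirconium-catalysed syn addition of Me–Al across the terminal alkyne places the methyl on the internal carbon, and acylation of the alkenyl–aluminium bond by the chloroformate proceeds with retention, so the methyl ends cis to the ester (E enoate).

Step 2
Reactants: 3 methyl (2E)-6-hydroxy-3-methylhex-2-enoate
Product: 4 methyl (2E)-3-methyl-6-oxohex-2-enoate
Conditions: Dess–Martin periodinane, NaHCO3, CH2Cl2, 0 °C to rt
Reagents that add atoms: none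
Why: Dess–Martin oxidation should stop cleanly at the aldehyde under buffered conditions that neither enolise it nor disturb the trisubstituted E enoate.

Step 3
Reactants: 4 methyl (2E)-3-methyl-6-oxohex-2-enoate; 5 2-methyl-1-(trimethylsilyloxy)prop-1-ene
Product: 6 methyl (2E)-6-hydroxy-3,7,7-trimethyl-8-oxooct-2-enoate (racemic at the carbinol carbon; carried on crude)
Conditions: BF3·OEt2 (1.1 equiv), CH2Cl2, −78 °C; aqueous NaHCO3
Reagents that add atoms: none
Why: Mukaiyama aldol addition: the dimethyl-substituted carbon of the silyl enol ether attacks the BF3-activated aldehyde to form the C3–C4 bond and the quaternary C4, the α-quaternary product aldehyde being too hindered to react on, and the new carbinol centre may stay racemic because step 5 removes it.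

Step 4
Reactants: 6 methyl (2E)-6-hydroxy-3,7,7-trimethyl-8-oxooct-2-enoate
Product: 7 methyl (2E,8E)-6-hydroxy-9-iodo-3,7,7-trimethylnona-2,8-dienoate (racemic)
Conditions: CrCl2 (6 equiv), CHI3 (2 equiv), THF/1,4-dioxane, 0 °C to rt
Reagents that add atoms: iodoform IC(I)I
Why: Takai iodo-olefination: the geminal dichromium species generated from CHI3 and divalent chromium adds to the aldehyde and eliminates to the E vinyl iodide (C5=C6), a preference that is strongest for α-branched aldehydes, while CrCl2 tolerates the free hydroxyl and the enoate.

Step 5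
Reactants: 7 methyl (2E,8E)-6-hydroxy-9-iodo-3,7,7-trimethylnona-2,8-dienoate
Product: 8 methyl (2E,8E)-9-iodo-3,7,7-trimethyl-6-oxonona-2,8-dienoate
Conditions: Dess–Martin periodinane, NaHCO3, CH2Cl2, rt
Reagents that add atoms: none
Why: Dess–Martin oxidation of the secondary alcohol gives the C3 ketone and deletes the racemic centre, and since C4 is quaternary the β,γ-unsaturated ketone cannot isomerise into conjugation with the vinyl iodide.

Step 6
Reactants: 8 methyl (2E,8E)-9-iodo-3,7,7-trimethyl-6-oxonona-2,8-dienoate
Product: 9 (2E,8E)-9-iodo-3,7,7-trimethyl-6-oxonona-2,8-dienoic acid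
Conditions: LiOH·H2O (3 equiv), THF/MeOH/H2O, rt to 40 °C; then 1 M HCl to pH 3
Reagents that add atoms: lithium hydroxide [Li+].[OH-]
Why: Saponification of the methyl ester by acyl–oxygen cleavage should be slow but clean for the β,β-disubstituted enoate, and aqueous LiOH affects neither the vinyl iodide nor the ketone, whose enolate has no strain-free ring to close onto the E enoate.

Step 7
Reactants: 9 (2E,8E)-9-iodo-3,7,7-trimethyl-6-oxonona-2,8-dienoic acid; 10 (S)-4-benzyl-2-oxazolidinone
Product: 13 (4S)-4-benzyl-3-[(2E,8E)-9-iodo-3,7,7-trimethyl-6-oxonona-2,8-dienoyl]-1,3-oxazolidin-2-one, via mixed pivalic anhydride 11 (not isolated), via lithium oxazolidinide 12 (not isolated)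
Conditions: 9, PivCl (1.05 equiv), Et3N (1.1 equiv), THF, −78 °C to 0 °C; separately 10, n-BuLi, THF, −78 °C; combine at −78 °C, then 0 °C; aqueous NH4Cl
Reagents that add atoms: none
Why: N-Acylation of the oxazolidinone through the mixed pivalic anhydride: the lithium amide anion attacks the enoyl carbonyl because the other carbonyl is shielded by tert-butyl, and the low temperature with only one equivalent of amine base avoids vinylketene formation, so the E enoate, the ketone and the vinyl iodide are carried through unchanged.

Step 8
Reactants: 13 (4S)-4-benzyl-3-[(2E,8E)-9-iodo-3,7,7-trimethyl-6-oxonona-2,8-dienoyl]-1,3-oxazolidin-2-one; 14 propargyl alcohol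
Product: 15 (4S)-4-benzyl-3-[(2E,8E)-12-hydroxy-3,7,7-trimethyl-6-oxododeca-2,8-dien-10-ynoyl]-1,3-oxazolidin-2-one
Conditions: PdCl2(PPh3)2 (3 mol %), CuI (6 mol %), i-Pr2NH, THF, rt
Reagents that add atoms: none
Why: Sonogashira coupling: oxidative addition of zerovalent palladium into the vinyl C–I bond and transmetalation with the copper acetylide of propargyl alcohol join C6 to C7 with retention of the E geometry at room temperature, where the hindered amine does not cleave the imide and the free hydroxyl needs no protection.

Step 9
Reactants: 15 (4S)-4-benzyl-3-[(2E,8E)-12-hydroxy-3,7,7-trimethyl-6-oxododeca-2,8-dien-10-ynoyl]-1,3-oxazolidin-2-one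
Product: 18 (4S)-4-benzyl-3-[(2E,8E)-3,7,7-trimethyl-6-oxododeca-2,8,10,11-tetraenoyl]-1,3-oxazolidin-2-one (vinylallene imide; used at once), via sulfonylhydrazine 16 (not isolated), via propargylic diazene 17 (not isolated)
Conditions: PPh3, DEAD, THF, −15 °C; then 2-nitrobenzenesulfonylhydrazide (NBSH), −15 °C, then 23 °C; quick silica plug, taken directly into step 10
Reagents that add atoms: none
Why: Myers allene synthesis: Mitsunobu N-alkylation of the sulfonylhydrazide by the primary propargylic alcohol gives 16, loss of 2-nitrobenzenesulfinic acid on warming gives the monoalkyl diazene 17, and its retro-ene loss of N2 transposes the π bond to the terminal allene (C7=C8=C12); the reagents are neutral, and the hindered α-quaternary ketone is not expected to condense with the hydrazide at −15 °C.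

Step 10
Reactants: 18 vinylallene imide
Product: 19 (4S)-4-benzyl-3-{[(1S,4aR,8aS)-5,5,8a-trimethyl-2-methylidene-6-oxo-1,2,4a,5,6,7,8,8a-octahydronaphthalen-1-yl]carbonyl}-1,3-oxazolidin-2-one, the trans-fused (5R,9S,10S)-3-oxodrima-6,8(12)-dien-11-oyl imide
Conditions: Me2AlCl (3 equiv), CH2Cl2 (0.01 M), −30 °C to 0 °C; aqueous potassium sodium tartrate
Reagents that add atoms: none
Why: Me2AlCl ionises on the imide to the cationic dimethylaluminium chelate of the two imide carbonyls (a further equivalent rests on the C3 ketone), and this locked s-cis enoyl unit undergoes a concerted, asynchronous intramolecular Diels–Alder reaction with the tethered vinylallene, in which C5=C6–C7=C8 is the diene and the C8=C12 bond stays behind as the exocyclic methylene. The closest known reaction types are the Me2AlCl-promoted intramolecular Diels–Alder of (E,E)-trienoyl oxazolidinone imides to trans-fused bicycles and the intramolecular Diels–Alder of vinylallenes to ring-fused methylenecyclohexenes; their union on a β,β-disubstituted enoyl imide is untested but uses only these established bond-forming events. Ring B is closed by the cycloaddition itself (bonds C5–C10 and C8–C9), and ring A is closed in the fused mode through the four-carbon C1–C4 tether, which folds as a chair on the exo side of the dienophile. C9 is set by the auxiliary, whose benzyl group in the chelated (S)-oxazolidinone covers the Cα Re face so that the diene bonds to the Si face; C10 follows from the E dienophile, which keeps the methyl cis to C11; C5 follows from the endo placement of the imide carbonyl under the E diene, which puts H-5 anti to the C10 methyl (trans fusion). The step therefore needs Si-face and endo selectivity together with enough reactivity to build the quaternary C10 beside C4, and these should be secured by the rigid chelate, the E geometry of both partners, the gem-dimethyl group and sp2 C3 (easier folding, no competing tether stereocentre) and the unhindered sp allene terminus C8. The main doubt is the syn-axial contact between the C10 methyl and the axial C4 methyl in the trans-fusing transition state.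

Step 11
Reactants: 19 trans-fused keto imide
Product: 20 (4S)-4-benzyl-3-{[(1S,4aR,6R,8aS)-6-hydroxy-5,5,8a-trimethyl-2-methylidene-1,2,4a,5,6,7,8,8a-octahydronaphthalen-1-yl]carbonyl}-1,3-oxazolidin-2-one (3α-hydroxy imide)
Conditions: LiBH(s-Bu)3 (1.2 equiv), THF, −78 °C; aqueous NH4Cl (no alkaline peroxide work-up)
Reagents that add atoms: none
Why: Diastereoselective ketone reduction by a bulky trialkylborohydride: the reagent avoids the axial trajectory flanked by the axial hydrogens at C1 and C5 and attacks from the equatorial direction, as it does with other 4,4-dimethyl-3-oxo terpenoids, placing the hydroxyl axial (3α, cis to H-5, trans to the C10 methyl), and at −78 °C the ketone should be reduced well before the hindered imide.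

Step 12
Reactants: 20 3α-hydroxy imide
Product: 21 (3R,5R,9S,10S)-drima-6,8(12)-diene-3,11-diol (3α-OH axial, primary C11–OH on the β face)
Conditions: LiBH4, H2O (1 equiv), Et2O, 0 °C
Reagents that add atoms: none
Why: Reductive cleavage of the N-acyl oxazolidinone by water-activated LiBH4: hydride adds to the exocyclic carbonyl, the auxiliary is expelled and the aldehyde is reduced on to the primary alcohol without added base, so the allylic C9 centre is not epimerised and the C8=C12 bond is not drawn into conjugation.

Step 13
Reactants: 21 (3R,5R,9S,10S)-drima-6,8(12)-diene-3,11-diol; 22 umbelliferone (7-hydroxycoumarin)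
Product: 23 7-{[(3R,5R,9S,10S)-3-hydroxydrima-6,8(12)-dien-11-yl]oxy}-2H-chromen-2-one (CNP0259618.3)
Conditions: PPh3, DIAD, THF, 0 °C to rt
Reagents that add atoms: none
Why: Mitsunobu etherification: the PPh3–DIAD betaine activates only the primary C11 hydroxyl as its oxyphosphonium ion, which the acidic phenol of umbelliferone displaces by SN2 at the non-stereogenic CH2, while the axial neopentyl C3 hydroxyl is too hindered to be activated and keeps its configuration.

Compound list
1 | 4-pentyn-1-ol | C#CCCCO | starting material
2 | alkenylalane from syn-methylalumination of 1 (dimethylalumino group cis to the new methyl; hydroxyl as its dimethylaluminium alkoxide) | C[Al](C)OCCC/C(C)=C/[Al](C)C | intermediate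
3 | methyl (2E)-6-hydroxy-3-methylhex-2-enoate | OCCC/C(C)=C/C(=O)OC | intermediate
4 | methyl (2E)-3-methyl-6-oxohex-2-enoate | O=CCC/C(C)=C/C(=O)OC | intermediate
5 | 2-methyl-1-(trimethylsilyloxy)prop-1-ene | CC(C)=CO[Si](C)(C)C | starting material
6 | methyl (2E)-6-hydroxy-3,7,7-trimethyl-8-oxooct-2-enoate (racemic) | O=CC(C)(C)C(O)CC/C(C)=C/C(=O)OC | intermediate
7 | methyl (2E,8E)-6-hydroxy-9-iodo-3,7,7-trimethylnona-2,8-dienoate (racemic) | I/C=C/C(C)(C)C(O)CC/C(C)=C/C(=O)OC | intermediate
8 | methyl (2E,8E)-9-iodo-3,7,7-trimethyl-6-oxonona-2,8-dienoate | I/C=C/C(C)(C)C(=O)CC/C(C)=C/C(=O)OC | intermediate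
9 | (2E,8E)-9-iodo-3,7,7-trimethyl-6-oxonona-2,8-dienoic acid | I/C=C/C(C)(C)C(=O)CC/C(C)=C/C(=O)O | intermediate
10 | (S)-4-benzyl-2-oxazolidinone | O=C1N[C@@H](Cc2ccccc2)CO1 | starting material
11 | mixed anhydride of 9 with pivalic acid | I/C=C/C(C)(C)C(=O)CC/C(C)=C/C(=O)OC(=O)C(C)(C)C | intermediate
12 | lithium salt of (S)-4-benzyl-2-oxazolidinone (N-lithiated) | [Li]N1[C@@H](Cc2ccccc2)COC1=O | intermediate
13 | (4S)-4-benzyl-3-[(2E,8E)-9-iodo-3,7,7-trimethyl-6-oxonona-2,8-dienoyl]-1,3-oxazolidin-2-one | I/C=C/C(C)(C)C(=O)CC/C(C)=C/C(=O)N1[C@@H](Cc2ccccc2)COC1=O | intermediate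
14 | propargyl alcohol | C#CCO | starting material
15 | (4S)-4-benzyl-3-[(2E,8E)-12-hydroxy-3,7,7-trimethyl-6-oxododeca-2,8-dien-10-ynoyl]-1,3-oxazolidin-2-one | OCC#C/C=C/C(C)(C)C(=O)CC/C(C)=C/C(=O)N1[C@@H](Cc2ccccc2)COC1=O | intermediate
16 | Mitsunobu adduct of 15: the propargylic CH2 carries N(NH2)SO2(2-nitrophenyl) | NN(CC#C/C=C/C(C)(C)C(=O)CC/C(C)=C/C(=O)N1[C@@H](Cc2ccccc2)COC1=O)S(=O)(=O)c1ccccc1[N+](=O)[O-] | intermediate
17 | propargylic monoalkyl diazene (the propargylic CH2 carries N=NH) | N=NCC#C/C=C/C(C)(C)C(=O)CC/C(C)=C/C(=O)N1[C@@H](Cc2ccccc2)COC1=O | intermediate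
18 | (4S)-4-benzyl-3-[(2E,8E)-3,7,7-trimethyl-6-oxododeca-2,8,10,11-tetraenoyl]-1,3-oxazolidin-2-one (vinylallene imide) | C=C=C/C=C/C(C)(C)C(=O)CC/C(C)=C/C(=O)N1[C@@H](Cc2ccccc2)COC1=O | intermediate
19 | trans-fused (5R,9S,10S)-3-oxodrima-6,8(12)-dien-11-oyl imide of (S)-4-benzyl-2-oxazolidinone | C=C1C=C[C@H]2C(C)(C)C(=O)CC[C@]2(C)[C@H]1C(=O)N1[C@@H](Cc2ccccc2)COC1=O | intermediate
20 | (3R,5R,9S,10S)-3-hydroxydrima-6,8(12)-dien-11-oyl imide of (S)-4-benzyl-2-oxazolidinone (3α-OH) | C=C1C=C[C@H]2C(C)(C)[C@H](O)CC[C@]2(C)[C@H]1C(=O)N1[C@@H](Cc2ccccc2)COC1=O | intermediate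
21 | (3R,5R,9S,10S)-drima-6,8(12)-diene-3,11-diol | C=C1C=C[C@H]2C(C)(C)[C@H](O)CC[C@]2(C)[C@H]1CO | intermediate
22 | umbelliferone (7-hydroxycoumarin) | Oc1ccc2ccc(=O)oc2c1 | starting material
23 | 7-{[(3R,5R,9S,10S)-3-hydroxydrima-6,8(12)-dien-11-yl]oxy}-2H-chromen-2-one (CNP0259618.3) | C=C1C=C[C@H]2C(C)(C)[C@H](O)CC[C@]2(C)[C@H]1COc1ccc2ccc(=O)oc2c1 | target

Total step count: 13
Longest linear sequence: 13 steps (1 to 23); compounds 5, 10, 14 and 22 are bought and enter directly.

Steps most likely to fail

1. Step 10 (key cycloaddition). The β,β-disubstituted dienophile may be too unreactive to build the quaternary C10 next to C4, the Lewis acid may oligomerise the vinylallene, or endo and facial control may erode. The fallback sets out from 18 and abandons the Lewis acid. The cycloaddition would be run thermally at high dilution (toluene, BHT, 90–110 °C), a mode in which tethered vinylallenes are known to cyclise. The auxiliary then no longer induces the stereochemistry but serves as a covalent resolving handle: the diastereomeric imides are separated on silica and the route is rejoined at 19. No compound outside the list arises on this way (F0).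

2. Step 12 (auxiliary removal). Hydride may attack the ring carbonyl of the oxazolidinone and open it, because the acyl carbonyl is screened by the quaternary C10; the reduction may also stall. The fallback sets out from 20 and splits the operation into hydrolysis and reduction. LiOH with H2O2 (THF/H2O, 0 °C, short contact, Na2SO3 quench) is used because the hydroperoxide anion selects the exocyclic carbonyl even in hindered imides and is only weakly basic. It should give (3R,5R,9S,10S)-3-hydroxydrima-6,8(12)-dien-11-oic acid F1. Reduction of F1 with LiAlH4 (THF, 0 °C) rejoins the route at 21. The hydrolysis is kept cold and brief so that the C8=C12 bond does not migrate into conjugation.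

3. Step 13 (etherification). SN2 displacement at the β-branched C11 beside C10 may be slow, and the oxyphosphonium ion may instead eliminate toward the allylic C9. The fallback sets out from 21 and forms the ether bond from the arene side, so that C11 is never a reaction centre. This is a palladium-catalysed C–O coupling of the primary alcohol with 7-bromocoumarin (Brc1ccc2ccc(=O)oc2c1; [Pd(allyl)Cl]2, the biaryl phosphine RockPhos, Cs2CO3, toluene, 80 °C). The hindered axial C3 hydroxyl should not compete, and the route is rejoined directly at 23. No compound outside the list arises on this way (F0).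

Further compounds
F0 | step 10 | none | none
F1 | step 12 | (3R,5R,9S,10S)-3-hydroxydrima-6,8(12)-dien-11-oic acid | C=C1C=C[C@H]2C(C)(C)[C@H](O)CC[C@]2(C)[C@H]1C(=O)O
F0 | step 13 | none | none
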